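**Plan**
- Retrosynthesis: the quinone goes back to a 1,4-diaryl-2,3,5,6-tetramethoxybenzene (redox only). In each indole the bonds C3a–C4 and C7–C7a are cut, removing C4–C7 as a four-carbon bis-acetal and leaving a 2,3-disubstituted pyrrole.
- Each pyrrole is then cut at N1–C5 and C3–C4 (C4 and C5 from one molecule of acetylene per ring, N from a ketoxime). The bis-ketone is cut at its two aryl–CH2 bonds (ketone α-arylation of a dibromoarene).
- Forward: the central ring is bought and dibrominated, both side chains are joined, both pyrrole rings form together, both benzo rings are fused on together, and the quinone is unveiled last.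
- Enabling feature: the benzo ring of each indole (C4, C5, C6, C7) carries only hydrogen. In the pyrrole precursor C2 (tert-alkyl) and C3 (aryl) are occupied, so C4 and C5 are the only free ring carbons for a double Friedel–Crafts annulation.
- Stereochemistry: the target has no stereocentre and no stereogenic double bond, so nothing has to be set.

Key step: step 6

Remark: compounds 1, 3, 7 and 10 are taken as commercial; the bis-oxime 6 is drawn E,E, but either oxime geometry serves in step 5.

**Step 1**
Reactants: 1 1,2,4,5-tetramethoxybenzene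
Product: 2 1,4-dibromo-2,3,5,6-tetramethoxybenzene
Conditions: NBS (2.1 equiv), MeCN, 0 °C to rt
Reagents that add atoms: N-bromosuccinimide, O=C1CCC(=O)N1Br
Why: Electrophilic aromatic bromination of a very electron-rich arene whose only two free positions, each flanked by two methoxy groups, are para to one another, so the dibromide should form as a single isomer.

**Step 2**
Reactants: 3 2,2-dimethylbut-3-enoic acid
Product: 4 3,3-dimethylpent-4-en-2-one
Conditions: MeLi (2.2 equiv), Et2O, 0 °C to rt; then H2O
Reagents that add atoms: methyllithium, [Li]C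
Why: Methyl ketone synthesis from a carboxylic acid and an organolithium: the lithium carboxylate takes up one methyllithium to a gem-dialkoxide that collapses to the ketone only on aqueous work-up, and the α-quaternary carbon disfavours over-addition.

**Step 3**
Reactants: 2 1,4-dibromo-2,3,5,6-tetramethoxybenzene; 4 3,3-dimethylpent-4-en-2-one (3 equiv)
Product: 5 1,1'-(2,3,5,6-tetramethoxy-1,4-phenylene)bis(3,3-dimethylpent-4-en-2-one)
Conditions: Pd2(dba)3 (cat.), XPhos (cat.), NaOtBu, toluene, 80 °C
Reagents that add atoms: none
Why: Twofold palladium-catalysed ketone α-arylation (Buchwald–Hartwig type) of a pinacolone-like methyl ketone that can enolise only toward its methyl group; the bulky biaryl phosphine should cope with the di-ortho-methoxy aryl bromide, and the hindered benzyl ketone formed resists a second arylation.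

**Step 4**
Reactants: 5 1,1'-(2,3,5,6-tetramethoxy-1,4-phenylene)bis(3,3-dimethylpent-4-en-2-one)
Product: 6 (2E,2'E)-1,1'-(2,3,5,6-tetramethoxy-1,4-phenylene)bis(3,3-dimethylpent-4-en-2-one) dioxime
Conditions: NH2OH·HCl, NaOAc, EtOH/H2O, reflux
Reagents that add atoms: hydroxylamine hydrochloride, NO.Cl
Why: Oxime condensation of a ketone, which works even for tert-alkyl ketones of the pinacolone type; the hydroxyl group should settle anti to the quaternary carbon.

**Step 5**
Reactants: 6 (2E,2'E)-1,1'-(2,3,5,6-tetramethoxy-1,4-phenylene)bis(3,3-dimethylpent-4-en-2-one) dioxime; 7 acetylene (2 equiv)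
Product: 9 3,3'-(2,3,5,6-tetramethoxy-1,4-phenylene)bis[2-(2-methylbut-3-en-2-yl)-1H-pyrrole], via bis(O-vinyl oxime) 8 (not isolated)
Conditions: acetylene stream (1 atm), KOH, DMSO, 100 °C
Reagents that add atoms: none
Why: Trofimov pyrrole synthesis, in which each of the two oxime groups takes up one molecule of acetylene from the gas stream: the oximate adds to acetylene in KOH/DMSO, the O-vinyl oxime tautomerises toward its only α-CH2 (the benzylic one), a [3,3]-sigmatropic shift and cyclodehydration follow, so the aryl group ends at C3 and the tert-alkyl group at C2, while the vinyl groups on quaternary carbons cannot migrate in base and the C2 tert-alkyl group slows N-vinylation.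

**Step 6**
Reactants: 9 3,3'-(2,3,5,6-tetramethoxy-1,4-phenylene)bis[2-(2-methylbut-3-en-2-yl)-1H-pyrrole]; 10 1,1,4,4-tetramethoxybutane (4 equiv)
Product: 12 3,3'-(2,3,5,6-tetramethoxy-1,4-phenylene)bis[2-(2-methylbut-3-en-2-yl)-1H-indole], via bis(4,7-dimethoxytetrahydroindole) 11 (not isolated)
Conditions: Zn(OTf)2 (20 mol %), ClCH2CH2Cl, 4 Å MS, 60 °C, high dilution
Reagents that add atoms: none
Why: Zn(OTf)2 ionises one acetal end of 10 to an oxocarbenium ion that is attacked by the free α-carbon C5 of each pyrrole (the future C7–C7a bond), the second acetal end then alkylates the neighbouring C4 (the future C3a–C4 bond) to give 11, and two losses of methanol through pyrrole-stabilised cations aromatise each new ring without any oxidant. The closest known reaction type is the acid-catalysed benzannulation of pyrroles to indoles and of indoles to carbazoles with 1,4-dicarbonyl compounds or their acetals (double Friedel–Crafts hydroxyalkylation followed by elimination). Each of the two benzo rings closes in the same mode, a 6-exo-trig Friedel–Crafts cyclisation of the pyrrole β-carbon C4 onto the tethered oxocarbenium ion. No stereocentre remains in 12, since the methoxy-bearing centres of 11 are transient and erased on elimination. The step needs closure at C4 instead of N1 (which would lead to an indolizine) and reaction at the pyrroles only: C4 and C5 are the sole unsubstituted ring carbons, a neutral pyrrole nitrogen is a poor nucleophile under acid and its N,O-aminal would form reversibly, the central arene is fully substituted and the monosubstituted alkenes are far less nucleophilic than a pyrrole. A weak Lewis acid, excess 10, sieves to bind methanol and dilution are chosen to spare the acid-labile 1,1-dimethylallyl groups and to suppress bridging of two pyrroles by one dialdehyde unit.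

**Step 7**
Reactants: 12 3,3'-(2,3,5,6-tetramethoxy-1,4-phenylene)bis[2-(2-methylbut-3-en-2-yl)-1H-indole]
Product: 13 2,5-dimethoxy-3,6-bis[2-(2-methylbut-3-en-2-yl)-1H-indol-3-yl]cyclohexa-2,5-diene-1,4-dione
Conditions: (NH4)2Ce(NO3)6 (2.2 equiv), MeCN/H2O, 0 °C
Reagents that add atoms: water, O
Why: Oxidative demethylation of a para-dimethoxyarene by tetravalent cerium: two single-electron oxidations of the central ring, attack of water at two para methoxy-bearing carbons and loss of methanol give the quinone, both para pairs being equivalent by symmetry, while C2 and C3 of each indole are shielded by the tert-alkyl group and the twisted central ring.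

**Compound list**
1 | 1,2,4,5-tetramethoxybenzene | COc1cc(OC)c(OC)cc1OC | starting material
2 | 1,4-dibromo-2,3,5,6-tetramethoxybenzene | COc1c(OC)c(Br)c(OC)c(OC)c1Br | intermediate
3 | 2,2-dimethylbut-3-enoic acid | C=CC(C)(C)C(=O)O | starting material
4 | 3,3-dimethylpent-4-en-2-one | C=CC(C)(C)C(C)=O | intermediate
5 | 1,1'-(2,3,5,6-tetramethoxy-1,4-phenylene)bis(3,3-dimethylpent-4-en-2-one) | COc1c(OC)c(CC(=O)C(C)(C)C=C)c(OC)c(OC)c1CC(=O)C(C)(C)C=C | intermediate
6 | (2E,2'E)-1,1'-(2,3,5,6-tetramethoxy-1,4-phenylene)bis(3,3-dimethylpent-4-en-2-one) dioxime | COc1c(OC)c(C/C(=N\O)C(C)(C)C=C)c(OC)c(OC)c1C/C(=N\O)C(C)(C)C=C | intermediate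
7 | acetylene | C#C | starting material
8 | 1,1'-(2,3,5,6-tetramethoxy-1,4-phenylene)bis(3,3-dimethylpent-4-en-2-one) bis(O-vinyl oxime) | COc1c(OC)c(C/C(=N\OC=C)C(C)(C)C=C)c(OC)c(OC)c1C/C(=N\OC=C)C(C)(C)C=C | intermediate
9 | 3,3'-(2,3,5,6-tetramethoxy-1,4-phenylene)bis[2-(2-methylbut-3-en-2-yl)-1H-pyrrole] | COc1c(OC)c(-c2cc[nH]c2C(C)(C)C=C)c(OC)c(OC)c1-c1cc[nH]c1C(C)(C)C=C | intermediate
10 | 1,1,4,4-tetramethoxybutane | COC(OC)CCC(OC)OC | starting material
11 | 3,3'-(2,3,5,6-tetramethoxy-1,4-phenylene)bis[4,7-dimethoxy-2-(2-methylbut-3-en-2-yl)-4,5,6,7-tetrahydro-1H-indole], mixture of diastereomers | COc1c(OC)c(-c2c(C(C)(C)C=C)[nH]c3c2C(OC)CCC3OC)c(OC)c(OC)c1-c1c(C(C)(C)C=C)[nH]c2c1C(OC)CCC2OC | intermediate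
12 | 3,3'-(2,3,5,6-tetramethoxy-1,4-phenylene)bis[2-(2-methylbut-3-en-2-yl)-1H-indole] | COc1c(OC)c(-c2c(C(C)(C)C=C)[nH]c3ccccc23)c(OC)c(OC)c1-c1c(C(C)(C)C=C)[nH]c2ccccc12 | intermediate
13 | 2,5-dimethoxy-3,6-bis[2-(2-methylbut-3-en-2-yl)-1H-indol-3-yl]cyclohexa-2,5-diene-1,4-dione | C=CC(C)(C)c1[nH]c2ccccc2c1C1=C(OC)C(=O)C(c2c(C(C)(C)C=C)[nH]c3ccccc23)=C(OC)C1=O | target

**Step count**
Total: 7 steps. Longest linear sequence: 6 steps (steps 1, 3, 4, 5, 6, 7 from compound 1; equally steps 2 to 7 from compound 3).

**Steps most likely to fail**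

Step 6. Acid-induced loss or migration of the 1,1-dimethylallyl groups, bridging of two pyrroles by one dialdehyde unit (oligomerisation), or slow closure at C4 next to the bulky C3 aryl group could stop the annulation short of the bis-indole. The fallback sets out from bis-ketone 5. Condensation with phenylhydrazine (EtOH, cat. AcOH, reflux) should give 1,1'-(2,3,5,6-tetramethoxy-1,4-phenylene)bis(3,3-dimethylpent-4-en-2-one) bis(phenylhydrazone) F1. Fischer indolisation of this compound (ZnCl2, 100 °C, or hot AcOH) can form the ene-hydrazine only toward the benzylic CH2 and so should close both indoles with the aryl group at C3 and the tert-alkyl group at C2. It comes back to the route at compound 12.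

Step 5. Over-vinylation at nitrogen, conversion of only one of the two oximes, or base-induced decomposition at 100 °C could erode the bis-pyrrole. The fallback sets out from bis-ketone 5. Double alkylation of the benzylic enolates with 2-bromo-1,1-diethoxyethane (NaH, NaI, DMSO, 60 °C) should give 3,3'-(2,3,5,6-tetramethoxy-1,4-phenylene)bis(1,1-diethoxy-5,5-dimethylhept-6-en-4-one) F2 as a diastereomer mixture. Paal–Knorr condensation with NH4OAc in warm aqueous AcOH unmasks the two aldehydes and closes both pyrrole rings. It comes back to the route at compound 9.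

Step 7. Competing single-electron oxidation of the indole rings, with oxygenation or cleavage at C2–C3, or over-oxidation in the acidic nitrate medium could consume the material at the last stage. The fallback sets out from compound 12. Anodic oxidation at a platinum anode in KOH/MeOH (constant current, 0 °C) should give 3,3'-(2,3,3,5,6,6-hexamethoxycyclohexa-1,4-diene-1,4-diyl)bis[2-(2-methylbut-3-en-2-yl)-1H-indole] F3, the quinone bis(dimethyl ketal). Hydrolysis with dilute aqueous AcOH in acetone at rt releases the quinone. It comes back to the route at compound 13.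

**Further compounds**
F1 | step 6 | 1,1'-(2,3,5,6-tetramethoxy-1,4-phenylene)bis(3,3-dimethylpent-4-en-2-one) bis(phenylhydrazone) | COc1c(OC)c(C/C(=N\Nc2ccccc2)C(C)(C)C=C)c(OC)c(OC)c1C/C(=N\Nc1ccccc1)C(C)(C)C=C
F2 | step 5 | 3,3'-(2,3,5,6-tetramethoxy-1,4-phenylene)bis(1,1-diethoxy-5,5-dimethylhept-6-en-4-one), mixture of diastereomers | COc1c(OC)c(C(CC(OCC)OCC)C(=O)C(C)(C)C=C)c(OC)c(OC)c1C(CC(OCC)OCC)C(=O)C(C)(C)C=C
F3 | step 7 | 3,3'-(2,3,3,5,6,6-hexamethoxycyclohexa-1,4-diene-1,4-diyl)bis[2-(2-methylbut-3-en-2-yl)-1H-indole] | COC1=C(c2c(C(C)(C)C=C)[nH]c3ccccc23)C(OC)(OC)C(OC)=C(c2c(C(C)(C)C=C)[nH]c3ccccc23)C1(OC)OC
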